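In a one-step world the product would simply be the substrate lost, so I worked with the fraction of substrate left, f, and asked what became of the rest.

| setting | ochre | violet | green | Friday's | Sunday's | Wednesday's | Thursday's |
|---|---|---|---|---|---|---|---|
| substrate | 0.050 M | 0.050 M | 0.075 M | 0.050 M | 0.050 M | 0.050 M | 0.050 M |
| solid partner | 1.3 equiv | 3 equiv | 2 equiv | 2.00 equiv | 2.00 equiv | 2.00 equiv | 2.00 equiv |
| temperature | 15 °C | 50 °C | 15 °C | 80 °C | 50 °C |  | 20 °C |
| remark | run made earlier | run made earlier | run made earlier |  |  | at 80 °C until 12 h, from then on at 20 °C |  |
| time |  |  |  | 25 h | 25 h | 25 h | 25 h |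

| run | time / h | product / % | substrate / % |
|---|---|---|---|
| ochre | 96.0 | 0 | 98.6 |
| ochre | 192 | 2.1 | 93.4 |
| ochre | 240 | 3.3 | 92.4 |
| ochre | 360 | 6.3 | 88.0 |
| ochre | 480 | 11.0 | 84.8 |
| ochre | 600 | 14.9 | 81.3 |
| violet | 20.0 | 8.6 | 37.6 |
| violet | 40.0 | 20.8 | 13.3 |
| violet | 72.0 | 38.1 | 2.9 |
| violet | 96.0 | 54.3 | 0.2 |
| violet | 120 | 66.3 | 1.3 |
| green | 50.0 | 0.5 | 98.3 |
| green | 96.0 | 0 | 97.8 |
| green | 192 | 3.3 | 94.9 |
| green | 288 | 5.7 | 91.2 |
| green | 600 | 14.6 | 83.6 |

(standard deviation of a reading: 1 percentage point)

- solid partner is a solid; its amount is given per volume of the solution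
- on the list of suspects stand: substrate -> intermediate; fresh partner + intermediate -> product; solid partner <-> fresh partner
- at the start none of the solid partner is in solution

- the flask that comes out highest in amount of product, in percent of the substrate charged, or "all alike" when all lie within 1.5 percentage points (Friday's / Sunday's / Wednesday's / Thursday's / all alike)
- product at the end, in percent of the substrate charged, Friday's
- product at the end, in percent of the substrate charged, Sunday's
- product at the end, in percent of the substrate charged, Wednesday's
- product at the end, in percent of the substrate charged, Thursday's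

The violet run refuses the one-step reading. Between its first two readings f falls at k = 0.0520 /h, yet at 72.0 h it shows substrate 2.9% and product 38.1%, so the balance, 59.0%, is intermediate. From 40.0 h to 96.0 h that intermediate fell from 65.9% to 45.5%, while the pace of product went from 0.00541 /h to 0.00675 /h of the charge. Because the pace did not fall with the stock, I read the dissolving of solid partner as the rate-limiting step and took from that stretch 0.00598 /h as the feed s, the share of the charge per hour that fresh partner brings to product. With intermediate standing ready, product at time t is then about s·t.

Sunday's flask looks nearly the same as the violet run, with 2.00 equiv of solid partner against 3 equiv. The violet run was my one run at 50 °C, so no reading tested that difference there, and I assumed that it did not part them. So I read Sunday's product off the violet run at 25 h, about 11.6%, with f near 27.3%. I had read s at 50 °C and held it at 80 °C as a bet, which gave Friday's about 15.0% and Wednesday's about 7.18% plus what its cold hours add.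

The forecast, on the ground “This suggests supply of fresh partner by slow dissolution limits the rate.”, put Friday's highest, with 33% there, 10.5% for Sunday's, 19% for Wednesday's and 0.1% for Thursday's. Its Friday's and Wednesday's numbers stand above mine.

The flasks gave 15.7% for Friday's, 11.2% for Sunday's, 8.73% for Wednesday's and 0.0618% for Thursday's, with Friday's highest, and behind them ran:

    substrate → intermediate (k = 0.0510 /h, Ea = 112 kJ/mol)
    fresh partner + intermediate → product (k = 5.60 /M/h, Ea = 59.0 kJ/mol)
    solid partner ⇌ fresh partner, rate k3*(cs3 - [fresh partner]) while solid is left; crystals form when [fresh partner] > cs3 (solubility = 25.0 mM, k = 0.0130 /h)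
    (constants at 50 °C)

Friday's flask, at 15.7% against s·t of 15.0%, had not come to rest: at 25.0 h it still held intermediate 84.3%. At the pace s that stock needs 141 h more, and ten times the time adds 225 h; at 250 h Friday's flask stands at product 100% and intermediate 0%. Wednesday's flask held product 7.36% at the change against s·t of 7.18%. It added 1.4 percentage points by the end, and at 250 h it stands at product 75.6% with intermediate 24.4%.

The data are calculated with constants of no real substance; the scatter is artificial.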